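**Retrosynthetic overview**
1. The target (28) comes from its decamethyl ether 27 by BBr3 demethylation. In 27 the C3'–aryl bond comes from a decarboxylative arylation of a C3' carboxylic acid (trans to C2'), and the C6' styryl group from a Heck coupling of a C6' triflate.
2. Ring B (O1', C2', C3', C3a', C4'–C7', C7a') comes from ring contraction of flavanone 17. C3a' bears C3' and lies between C7a'–O1' and C4'–O, which is the C8a/C4a/C5 array of a 5,7-dioxygenated chroman-4-one whose C4a is bonded to the carbonyl carbon C4 beside C3. Shifting C4a from C4 to C3 makes C3'–C3a' and leaves C4 as the ester carbon.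
3. Flavanone 17 comes from a rhodium/chiral diene 1,4-addition of ring A boronic acid 13 (boron on C5 of ring A) to 5-methoxy-7-triflyloxychromone 16; this sets C2'.
4. Ring A (O1, C2, C3, C3a–C7a) comes from a rhodium carbene C–H insertion of a diaryldiazomethane into a 2,4-dimethoxybenzyl ether (sets C3), then acid equilibration of C2 to trans; the benzophenone comes from a Friedel–Crafts acylation.
5. Order of ring formation: dihydrofuran of ring A (step 4), pyranone ring brought in at C5 (step 9), pyranone contracted to the dihydrofuran of ring B (step 10).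

Key step: step 10

Remark: the sense of induction of Rh2(R-PTAD)4 (step 4) and of (R,R)-Ph-bod* (step 9) is assumed from the usual models for these catalysts; should either deliver the opposite sense, its mirror-image form is used.

Abbreviation in names: ArA = (2R,3R)-2-(2,4-dimethoxyphenyl)-3-(3,5-dimethoxyphenyl)-6-methoxy-2,3-dihydro-1-benzofuran-5-yl (trans ring A unit, bonded through C5). Primed locants refer to ring B.

**Step 1**
Reactants: 1 1-bromo-2,4-dimethoxybenzene; 2 3,5-dimethoxybenzoyl chloride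
Product: 4 (5-bromo-2-hydroxy-4-methoxyphenyl)(3,5-dimethoxyphenyl)methanone, via tetramethoxy ketone 3 (not isolated)
Conditions: AlCl3 (2.5 equiv), ClCH2CH2Cl, 0 °C → 50 °C; aq HCl
Reagents that add atoms: none
Why: Friedel–Crafts acylation should occur at the only open position that is para to one methoxy group and ortho to the other, and the aluminium chelate of the resulting ketone then cleaves only the methyl ether ortho to the carbonyl (chelation-assisted demethylation).

**Step 2**
Reactants: 4 (5-bromo-2-hydroxy-4-methoxyphenyl)(3,5-dimethoxyphenyl)methanone; 5 2,4-dimethoxybenzyl alcohol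
Product: 6 {5-bromo-2-[(2,4-dimethoxyphenyl)methoxy]-4-methoxyphenyl}(3,5-dimethoxyphenyl)methanone
Conditions: PPh3, DIAD, THF, 0 °C → rt
Reagents that add atoms: none
Why: Mitsunobu etherification of the acidic chelated phenol with a primary benzylic alcohol gives the aryl benzyl ether without recourse to the unstable 2,4-dimethoxybenzyl halide.

**Step 3**
Reactants: 6 {5-bromo-2-[(2,4-dimethoxyphenyl)methoxy]-4-methoxyphenyl}(3,5-dimethoxyphenyl)methanone
Product: 7 hydrazone of 6 (E/Z mixture)
Conditions: N2H4·H2O (10 equiv), AcOH (cat.), EtOH, 80 °C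
Reagents that add atoms: hydrazine (as hydrate), NN
Why: Acid-catalysed condensation of the diaryl ketone with hydrazine gives the free hydrazone, and its E/Z composition is irrelevant because both isomers give the same diazo compound.

**Step 4**
Reactants: 7 hydrazone of 6
Product: 9 (2S,3R)-5-bromo-2-(2,4-dimethoxyphenyl)-3-(3,5-dimethoxyphenyl)-6-methoxy-2,3-dihydro-1-benzofuran (cis), via diaryldiazomethane 8 (not isolated)
Conditions: activated MnO2 (8 equiv), CH2Cl2, 0 °C, filter; Rh2(R-PTAD)4 (1 mol %), CH2Cl2, 0 °C → rt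
Reagents that add atoms: none
Why: Hydrazone oxidation gives the diaryldiazomethane, whose donor/donor rhodium carbene undergoes enantioselective intramolecular 1,5 C–H insertion into the electron-rich benzylic ether CH2, the chiral carboxylate catalyst setting C3 (R) and delivering the cis-2,3-diaryl ring.

**Step 5**
Reactants: 9 (2S,3R)-5-bromo-2-(2,4-dimethoxyphenyl)-3-(3,5-dimethoxyphenyl)-6-methoxy-2,3-dihydro-1-benzofuran
Product: 10 (2R,3R)-5-bromo-2-(2,4-dimethoxyphenyl)-3-(3,5-dimethoxyphenyl)-6-methoxy-2,3-dihydro-1-benzofuran (trans; ArA–Br)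
Conditions: CF3CO2H (2 equiv), CH2Cl2, 0 °C → rt
Reagents that add atoms: none
Why: Acid-catalysed cis-to-trans epimerisation of a 2-aryl-2,3-dihydrobenzofuran: reversible heterolysis of the C2–O bond (cation stabilised by the 2,4-dimethoxyphenyl group) and reclosure by the phenol oxygen should equilibrate C2 to the more stable trans isomer, while C3 is not involved and fixes C2 as R.

**Step 6**
Reactants: 10 ArA–Br
Product: 13 ArA–B(OH)2 [(2R,3R)-2-(2,4-dimethoxyphenyl)-3-(3,5-dimethoxyphenyl)-6-methoxy-2,3-dihydro-1-benzofuran-5-yl]boronic acid, via aryllithium 11 (not isolated), via lithium aryltrimethoxyborate 12 (not isolated)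
Conditions: n-BuLi (1.05 equiv), THF, −78 °C; B(OMe)3, −78 °C → rt; 1 M HCl to pH 5, 0 °C
Reagents that add atoms: trimethyl borate, COB(OC)OC; water, O
Why: Bromine–lithium exchange at −78 °C is faster than deprotonation of the benzylic C2–H and C3–H, and trapping with the borate followed by mild hydrolysis gives the boronic acid with both stereocentres untouched.

**Step 7**
Reactants: 14 5,7-dihydroxy-4H-chromen-4-one
Product: 15 5-hydroxy-4-oxo-4H-chromen-7-yl trifluoromethanesulfonate
Conditions: PhNTf2 (1.05 equiv), Et3N, CH2Cl2, 0 °C → rt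
Reagents that add atoms: N-phenylbis(trifluoromethanesulfonimide), O=S(=O)(N(c1ccccc1)S(=O)(=O)C(F)(F)F)C(F)(F)F
Why: The 7-hydroxyl is more acidic and more nucleophilic than the 5-hydroxyl, which is hydrogen-bonded to the carbonyl, so O-sulfonylation should be selective for O7.

**Step 8**
Reactants: 15 5-hydroxy-4-oxo-4H-chromen-7-yl trifluoromethanesulfonate
Product: 16 5-methoxy-4-oxo-4H-chromen-7-yl trifluoromethanesulfonate
Conditions: MeI, K2CO3, DMF, rt
Reagents that add atoms: iodomethane, CI
Why: Williamson O-methylation of the remaining chelated phenol; the aryl triflate should tolerate anhydrous carbonate at room temperature.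

**Step 9**
Reactants: 13 ArA–B(OH)2; 16 5-methoxy-4-oxo-4H-chromen-7-yl trifluoromethanesulfonate (1.5 equiv)
Product: 17 (2R)-2-ArA-5-methoxy-4-oxo-3,4-dihydro-2H-chromen-7-yl trifluoromethanesulfonate
Conditions: [RhCl(C2H4)2]2 (2.5 mol %), (R,R)-Ph-bod* [(1R,4R)-2,5-diphenylbicyclo[2.2.2]octa-2,5-diene] (5.5 mol %), aq KOH (10 mol %), toluene, 30 °C
Reagents that add atoms: none
Why: Rhodium-catalysed asymmetric 1,4-addition of an arylboronic acid to a chromone (Hayashi–Miyaura reaction), in which the chiral diene decides the face of C2 (2R) independently of the remote ring A centres; rhodium–diene catalysts accept ortho-alkoxy arylboronic acids, the aryl triflate is inert to rhodium(I), and the low base loading limits opening of the flavanone to its chalcone.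

**Step 10**
Reactants: 17 (2R)-2-ArA-5-methoxy-4-oxo-3,4-dihydro-2H-chromen-7-yl trifluoromethanesulfonate
Product: 18 methyl (2R,3R)-2-ArA-4-methoxy-6-[(trifluoromethanesulfonyl)oxy]-2,3-dihydro-1-benzofuran-3-carboxylate (trans)
Conditions: PhI(OAc)2 (1.2 equiv), H2SO4 (0.3 equiv), HC(OMe)3, 0 °C → rt, under 1 h; aq NaHCO3
Reagents that add atoms: trimethyl orthoformate, COC(OC)OC
Why: Acid and orthoformate convert the C4 ketone into its methyl enol ether (C3=C4), which iodine(III) attacks at C3 on the face away from the C2 aryl group; methanol then adds at C4, and the aryl carbon C4a, antiperiplanar to the equatorial C3–I bond, shifts from C4 to C3 as iodobenzene leaves, the dimethoxycarbenium ion collapsing to the methyl ester. This is the known iodine(III) (or thallium(III)) oxidative ring contraction of flavanones to methyl trans-2-aryl-2,3-dihydrobenzofuran-3-carboxylates, a semipinacol-type 1,2-aryl shift. Ring B is closed by that shift (contraction of the pyranone, with C3'–C3a' made by migration and not by a cyclisation), so C3a' necessarily ends between O1' and the C4' oxygen. C3' is set by C2': anti iodination followed by inversion at C3 should place the ester trans to the C2' substituent (2'R,3'R), and C2' itself is not touched. The step needs migration of C4a in preference to the C2 aryl group (which would lead to an isoflavone) and attack of iodine(III) on the enol ether in preference to the methoxylated rings; the two oxygen substituents ortho to C4a and the antiperiplanar C4–C4a bond favour the contraction, and the 7-triflate lowers the nucleophilicity of the chromanone benzo ring without removing those donors. Low temperature, sub-stoichiometric acid and a short reaction time are chosen because acid can open the flavanone to its chalcone and ionise the benzylic C2–O bond of ring A.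

**Step 11**
Reactants: 19 2,4-dimethoxybenzaldehyde
Product: 20 2,4-dimethoxystyrene (1-ethenyl-2,4-dimethoxybenzene)
Conditions: Ph3PCH3Br, KOtBu, THF, 0 °C → rt
Reagents that add atoms: methyltriphenylphosphonium bromide, C[P+](c1ccccc1)(c1ccccc1)c1ccccc1.[Br-]
Why: Wittig methylenation of an aromatic aldehyde with the non-stabilised ylide; the styrene is made fresh because it polymerises on storage.

**Step 12**
Reactants: 18 methyl (2R,3R)-2-ArA-4-methoxy-6-[(trifluoromethanesulfonyl)oxy]-2,3-dihydro-1-benzofuran-3-carboxylate; 20 2,4-dimethoxystyrene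
Product: 21 methyl (2R,3R)-2-ArA-6-[(E)-2-(2,4-dimethoxyphenyl)ethenyl]-4-methoxy-2,3-dihydro-1-benzofuran-3-carboxylate
Conditions: PdCl2(PPh3)2 (5 mol %), LiCl (3 equiv), Et3N, DMF, 90 °C, dark
Reagents that add atoms: none
Why: Mizoroki–Heck coupling of the unhindered C6' triflate; chloride directs the reaction through the neutral pathway, so the electron-rich styrene should be arylated at its terminal carbon and syn insertion/syn β-hydride elimination give the E stilbene, while the trans ester is the thermodynamic isomer under the amine base.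

**Step 13**
Reactants: 21 methyl (2R,3R)-2-ArA-6-[(E)-2-(2,4-dimethoxyphenyl)ethenyl]-4-methoxy-2,3-dihydro-1-benzofuran-3-carboxylate
Product: 22 (2R,3R)-2-ArA-6-[(E)-2-(2,4-dimethoxyphenyl)ethenyl]-4-methoxy-2,3-dihydro-1-benzofuran-3-carboxylic acid
Conditions: LiOH·H2O, THF/MeOH/H2O, 40 °C; 1 M HCl to pH 4, 0 °C
Reagents that add atoms: lithium hydroxide, [Li+].[OH-]
Why: Saponification of the methyl ester; the trans arrangement at C2'/C3' is the thermodynamic one, so any enolisation at C3' under the basic conditions should not change it.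

**Step 14**
Reactants: 22 (2R,3R)-2-ArA-6-[(E)-2-(2,4-dimethoxyphenyl)ethenyl]-4-methoxy-2,3-dihydro-1-benzofuran-3-carboxylic acid
Product: 23 1,3-dioxoisoindolin-2-yl (2R,3R)-2-ArA-6-[(E)-2-(2,4-dimethoxyphenyl)ethenyl]-4-methoxy-2,3-dihydro-1-benzofuran-3-carboxylate
Conditions: N-hydroxyphthalimide, DIC, DMAP (cat.), CH2Cl2, rt
Reagents that add atoms: N-hydroxyphthalimide, O=C1c2ccccc2C(=O)N1O
Why: Carbodiimide (Steglich-type) esterification gives the redox-active N-acyloxyphthalimide under neutral conditions.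

**Step 15**
Reactants: 24 1-bromo-3,5-dimethoxybenzene
Product: 26 (3,5-dimethoxyphenyl)zinc chloride (THF solution, LiCl complex), via arylmagnesium bromide 25 (not isolated)
Conditions: Mg, LiCl, THF, rt; ZnCl2 (1.0 equiv), THF, 0 °C → rt
Reagents that add atoms: zinc chloride, Cl[Zn]Cl
Why: Grignard formation followed by transmetallation to zinc gives the arylzinc nucleophile used in decarboxylative Negishi-type couplings.

**Step 16**
Reactants: 23 redox-active ester; 26 (3,5-dimethoxyphenyl)zinc chloride (3 equiv)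
Product: 27 (2R,3R)-2-ArA-3-(3,5-dimethoxyphenyl)-6-[(E)-2-(2,4-dimethoxyphenyl)ethenyl]-4-methoxy-2,3-dihydro-1-benzofuran
Conditions: NiCl2·glyme (20 mol %), 4,4'-di-tert-butyl-2,2'-bipyridine (40 mol %), THF/DMF, rt, dark
Reagents that add atoms: none
Why: Nickel-catalysed decarboxylative arylation of a redox-active ester with an arylzinc reagent: single-electron reduction and loss of CO2 give a planar benzylic C3' radical, which should be captured by aryl-nickel on the face away from the C2' substituent, so that reductive elimination sets C3' (R) trans to C2'.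

**Step 17**
Reactants: 27 decamethyl ether of the target
Product: 28 target
Conditions: BBr3 (30 equiv), CH2Cl2, −78 °C → 0 °C, dark, argon; MeOH/ice quench
Reagents that add atoms: none
Why: Lewis-acid cleavage of the ten aryl methyl ethers; complexation of each oxygen by boron should temper the rings so that the stilbene and the benzylic C–O bonds survive, and any reversible opening at C2 or C2' should reclose to the trans isomers because C3 and C3' are not involved.

**Compound list**
1 | 1-bromo-2,4-dimethoxybenzene | COc1ccc(Br)c(OC)c1 | starting material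
2 | 3,5-dimethoxybenzoyl chloride | COc1cc(OC)cc(C(=O)Cl)c1 | starting material
3 | (5-bromo-2,4-dimethoxyphenyl)(3,5-dimethoxyphenyl)methanone | COc1cc(OC)cc(C(=O)c2cc(Br)c(OC)cc2OC)c1 | intermediate (not isolated)
4 | (5-bromo-2-hydroxy-4-methoxyphenyl)(3,5-dimethoxyphenyl)methanone | COc1cc(OC)cc(C(=O)c2cc(Br)c(OC)cc2O)c1 | intermediate
5 | 2,4-dimethoxybenzyl alcohol | COc1ccc(CO)c(OC)c1 | starting material
6 | {5-bromo-2-[(2,4-dimethoxyphenyl)methoxy]-4-methoxyphenyl}(3,5-dimethoxyphenyl)methanone | COc1cc(OC)cc(C(=O)c2cc(Br)c(OC)cc2OCc2ccc(OC)cc2OC)c1 | intermediate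
7 | hydrazone of 6 (E/Z mixture) | COc1cc(OC)cc(C(=NN)c2cc(Br)c(OC)cc2OCc2ccc(OC)cc2OC)c1 | intermediate
8 | {5-bromo-2-[(2,4-dimethoxyphenyl)methoxy]-4-methoxyphenyl}(3,5-dimethoxyphenyl)diazomethane | COc1cc(OC)cc(C(=[N+]=[N-])c2cc(Br)c(OC)cc2OCc2ccc(OC)cc2OC)c1 | intermediate (not isolated)
9 | (2S,3R)-5-bromo-2-(2,4-dimethoxyphenyl)-3-(3,5-dimethoxyphenyl)-6-methoxy-2,3-dihydro-1-benzofuran (cis) | COc1cc(OC)cc([C@@H]2c3cc(Br)c(OC)cc3O[C@@H]2c2ccc(OC)cc2OC)c1 | intermediate
10 | (2R,3R)-5-bromo-2-(2,4-dimethoxyphenyl)-3-(3,5-dimethoxyphenyl)-6-methoxy-2,3-dihydro-1-benzofuran (trans, ArA–Br) | COc1cc(OC)cc([C@@H]2c3cc(Br)c(OC)cc3O[C@H]2c2ccc(OC)cc2OC)c1 | intermediate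
11 | ArA–Li (5-lithio derivative of 10) | COc1cc(OC)cc([C@@H]2c3cc([Li])c(OC)cc3O[C@H]2c2ccc(OC)cc2OC)c1 | intermediate (not isolated)
12 | lithium trimethoxy(ArA)borate | COc1cc(OC)cc([C@@H]2c3cc([B-](OC)(OC)OC)c(OC)cc3O[C@H]2c2ccc(OC)cc2OC)c1.[Li+] | intermediate (not isolated)
13 | ArA–B(OH)2, [(2R,3R)-2-(2,4-dimethoxyphenyl)-3-(3,5-dimethoxyphenyl)-6-methoxy-2,3-dihydro-1-benzofuran-5-yl]boronic acid | COc1cc(OC)cc([C@@H]2c3cc(B(O)O)c(OC)cc3O[C@H]2c2ccc(OC)cc2OC)c1 | intermediate
14 | 5,7-dihydroxy-4H-chromen-4-one | O=c1ccoc2cc(O)cc(O)c12 | starting material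
15 | 5-hydroxy-4-oxo-4H-chromen-7-yl trifluoromethanesulfonate | O=c1ccoc2cc(OS(=O)(=O)C(F)(F)F)cc(O)c12 | intermediate
16 | 5-methoxy-4-oxo-4H-chromen-7-yl trifluoromethanesulfonate | COc1cc(OS(=O)(=O)C(F)(F)F)cc2occc(=O)c12 | intermediate
17 | (2R)-2-ArA-5-methoxy-4-oxo-3,4-dihydro-2H-chromen-7-yl trifluoromethanesulfonate (key-step precursor) | COc1cc(OC)cc([C@@H]2c3cc([C@H]4CC(=O)c5c(OC)cc(OS(=O)(=O)C(F)(F)F)cc5O4)c(OC)cc3O[C@H]2c2ccc(OC)cc2OC)c1 | intermediate
18 | methyl (2R,3R)-2-ArA-4-methoxy-6-[(trifluoromethanesulfonyl)oxy]-2,3-dihydro-1-benzofuran-3-carboxylate (key-step product) | COc1cc(OC)cc([C@@H]2c3cc([C@@H]4Oc5cc(OS(=O)(=O)C(F)(F)F)cc(OC)c5[C@H]4C(=O)OC)c(OC)cc3O[C@H]2c2ccc(OC)cc2OC)c1 | intermediate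
19 | 2,4-dimethoxybenzaldehyde | COc1ccc(C=O)c(OC)c1 | starting material
20 | 2,4-dimethoxystyrene | C=Cc1ccc(OC)cc1OC | intermediate
21 | methyl (2R,3R)-2-ArA-6-[(E)-2-(2,4-dimethoxyphenyl)ethenyl]-4-methoxy-2,3-dihydro-1-benzofuran-3-carboxylate | COc1cc(OC)cc([C@@H]2c3cc([C@@H]4Oc5cc(/C=C/c6ccc(OC)cc6OC)cc(OC)c5[C@H]4C(=O)OC)c(OC)cc3O[C@H]2c2ccc(OC)cc2OC)c1 | intermediate
22 | (2R,3R)-2-ArA-6-[(E)-2-(2,4-dimethoxyphenyl)ethenyl]-4-methoxy-2,3-dihydro-1-benzofuran-3-carboxylic acid | COc1cc(OC)cc([C@@H]2c3cc([C@@H]4Oc5cc(/C=C/c6ccc(OC)cc6OC)cc(OC)c5[C@H]4C(=O)O)c(OC)cc3O[C@H]2c2ccc(OC)cc2OC)c1 | intermediate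
23 | 1,3-dioxoisoindolin-2-yl ester of 22 | COc1cc(OC)cc([C@@H]2c3cc([C@@H]4Oc5cc(/C=C/c6ccc(OC)cc6OC)cc(OC)c5[C@H]4C(=O)ON4C(=O)c5ccccc5C4=O)c(OC)cc3O[C@H]2c2ccc(OC)cc2OC)c1 | intermediate
24 | 1-bromo-3,5-dimethoxybenzene | COc1cc(Br)cc(OC)c1 | starting material
25 | (3,5-dimethoxyphenyl)magnesium bromide | COc1cc(OC)cc([Mg]Br)c1 | intermediate (not isolated)
26 | (3,5-dimethoxyphenyl)zinc chloride | COc1cc(OC)cc([Zn]Cl)c1 | intermediate
27 | decamethyl ether of the target | COc1cc(OC)cc([C@@H]2c3cc([C@@H]4Oc5cc(/C=C/c6ccc(OC)cc6OC)cc(OC)c5[C@H]4c4cc(OC)cc(OC)c4)c(OC)cc3O[C@H]2c2ccc(OC)cc2OC)c1 | intermediate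
28 | target, (2R,3R,2'R,3'R) | Oc1cc(O)cc([C@@H]2c3cc([C@@H]4Oc5cc(/C=C/c6ccc(O)cc6O)cc(O)c5[C@H]4c4cc(O)cc(O)c4)c(O)cc3O[C@H]2c2ccc(O)cc2O)c1 | target

**Totals**
Total step count: 17. Longest linear sequence: 13 steps (steps 1–6, 9, 10, 12, 13, 14, 16, 17).

**Steps most likely to fail**

Step 10 (ring contraction). The acid may open the flavanone to its chalcone, with loss of the C2' configuration. The C2 aryl group may migrate in place of C4a. Iodine(III) may oxidise the methoxylated rings, or a phenol set free by acid opening of ring A. The fallback makes the same C4a shift as a Wolff rearrangement, without acid or oxidant, and sets out from flavanone 17. Treatment with LiHMDS and 2,2,2-trifluoroethyl trifluoroacetate at −78 °C should give the 3-trifluoroacetyl ketone F1. Detrifluoroacetylative diazo transfer (MsN3, Et3N, H2O, MeCN) then gives the 3-diazoflavanone F2. Irradiation (365 nm) in MeOH/THF contracts the ring to the methyl ester as a mixture of 18 and its C3' epimer, the cis ester F3. DBU in CH2Cl2 equilibrates F3 to the trans ester, and the route is rejoined at 18.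

Step 9 (asymmetric 1,4-addition). Protodeboronation of the electron-rich ortho-methoxy boronic acid may outrun the addition. Base may open the product to the chalcone, so that diastereomeric purity at C2' is lost. The fallback builds the flavanone by condensation and sets out from bromide 10. Lithiation to 11 and quenching with DMF gives the ring A aldehyde F4. Commercial 2',4'-dihydroxy-6'-methoxyacetophenone is triflated at the 4'-hydroxyl (PhNTf2, Et3N) to the acetophenone triflate F5. Pyrrolidine-mediated Claisen–Schmidt condensation of F4 with F5 (EtOH, 40 °C) gives the chalcone F6. Oxa-Michael cyclisation (NaOAc, EtOH, 60 °C) gives flavanone 17 together with its 2S epimer F7. The two are diastereomers and are separated by chromatography; F7 is returned to the cyclisation conditions, where it equilibrates through F6. The route is rejoined at 17.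

Step 16 (decarboxylative arylation). The stabilised benzylic radical may dimerise or be reduced instead of being captured at nickel, or the facial selectivity at C3' may be poor. The fallback separates radical generation from C–C bond formation and sets out from redox-active ester 23. Copper-catalysed decarboxylative borylation (Cu(acac)2, B2pin2, LiOH·H2O, MgCl2, dioxane/DMF, rt) should give the trans C3' pinacol boronate F8. Stereoretentive Suzuki–Miyaura coupling of this secondary benzylic boronate with 1-bromo-3,5-dimethoxybenzene 24 (Pd2(dba)3, PPh3, Ag2O, DME, 80 °C) rejoins the route at 27.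

**Further compounds**
F1 | step 10 | (2R)-2-ArA-5-methoxy-4-oxo-3-(trifluoroacetyl)-3,4-dihydro-2H-chromen-7-yl trifluoromethanesulfonate (C3 not defined, enolised) | COc1cc(OC)cc([C@@H]2c3cc([C@H]4C(C(=O)C(F)(F)F)C(=O)c5c(OC)cc(OS(=O)(=O)C(F)(F)F)cc5O4)c(OC)cc3O[C@H]2c2ccc(OC)cc2OC)c1
F2 | step 10 | (2S)-2-ArA-3-diazo-5-methoxy-4-oxo-3,4-dihydro-2H-chromen-7-yl trifluoromethanesulfonate (same spatial arrangement at C2 as 17; the descriptor changes with the priorities) | COc1cc(OC)cc([C@@H]2c3cc([C@H]4C(=[N+]=[N-])C(=O)c5c(OC)cc(OS(=O)(=O)C(F)(F)F)cc5O4)c(OC)cc3O[C@H]2c2ccc(OC)cc2OC)c1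
F3 | step 10 | methyl (2R,3S)-2-ArA-4-methoxy-6-[(trifluoromethanesulfonyl)oxy]-2,3-dihydro-1-benzofuran-3-carboxylate (cis) | COc1cc(OC)cc([C@@H]2c3cc([C@@H]4Oc5cc(OS(=O)(=O)C(F)(F)F)cc(OC)c5[C@@H]4C(=O)OC)c(OC)cc3O[C@H]2c2ccc(OC)cc2OC)c1
F4 | step 9 | (2R,3R)-2-(2,4-dimethoxyphenyl)-3-(3,5-dimethoxyphenyl)-6-methoxy-2,3-dihydro-1-benzofuran-5-carbaldehyde | COc1cc(OC)cc([C@@H]2c3cc(C=O)c(OC)cc3O[C@H]2c2ccc(OC)cc2OC)c1
F5 | step 9 | 4-acetyl-3-hydroxy-5-methoxyphenyl trifluoromethanesulfonate | CC(=O)c1c(O)cc(OS(=O)(=O)C(F)(F)F)cc1OC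
F6 | step 9 | 3-hydroxy-5-methoxy-4-[(E)-3-ArA-prop-2-enoyl]phenyl trifluoromethanesulfonate (chalcone) | COc1cc(OC)cc([C@@H]2c3cc(/C=C/C(=O)c4c(O)cc(OS(=O)(=O)C(F)(F)F)cc4OC)c(OC)cc3O[C@H]2c2ccc(OC)cc2OC)c1
F7 | step 9 | (2S)-2-ArA-5-methoxy-4-oxo-3,4-dihydro-2H-chromen-7-yl trifluoromethanesulfonate (C2 epimer of 17) | COc1cc(OC)cc([C@@H]2c3cc([C@@H]4CC(=O)c5c(OC)cc(OS(=O)(=O)C(F)(F)F)cc5O4)c(OC)cc3O[C@H]2c2ccc(OC)cc2OC)c1
F8 | step 16 | 2-{(2R,3R)-2-ArA-6-[(E)-2-(2,4-dimethoxyphenyl)ethenyl]-4-methoxy-2,3-dihydro-1-benzofuran-3-yl}-4,4,5,5-tetramethyl-1,3,2-dioxaborolane (trans) | COc1cc(OC)cc([C@@H]2c3cc([C@@H]4Oc5cc(/C=C/c6ccc(OC)cc6OC)cc(OC)c5[C@H]4B4OC(C)(C)C(C)(C)O4)c(OC)cc3O[C@H]2c2ccc(OC)cc2OC)c1
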